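(Readings and results are simulated with constants of no real substance; noise was put on by code.)

Per minute and per unit of target, the over-reaction product forms at a rate I can read from the two earlier runs, elm and oak, and that rate is what I carry to the new flask.

the same everywhere: free catalyst 20 mol%; second catalyst 0.1 mol%
- elm: starting material 0.025 M; reagent 2 equiv; run made earlier
- oak: starting material 0.038 M; reagent 2 equiv; run made earlier
- flask: starting material 0.050 M; reagent 2.00 equiv; time 30 min

| run | time / min | over-reaction product / % | target / % | starting material / % |
|---|---|---|---|---|
| elm | 5.00 | 9.6 | 10.3 | 35.2 |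
| elm | 10.0 | 29.9 | 14.6 | 12.2 |
| elm | 15.0 | 45.3 | 13.3 | 4.4 |
| elm | 20.0 | 57.1 | 12.1 | 1.5 |
| elm | 25.0 | 64.7 | 10.4 | 0.7 |
| oak | 5.00 | 30.0 | 12.1 | 20.5 |
| oak | 10.0 | 58.2 | 10.4 | 4.1 |
| oak | 15.0 | 71.8 | 8.2 | 1.5 |
| oak | 20.0 | 78.9 | 5.5 | 0.6 |
| oak | 25.0 | 83.0 | 4.6 | 0 |

(readings scatter by 0.3 percentage points)

* ratio of over-reaction product to target at 20 s
* ratio of over-reaction product to target at 3.0 min
* ratio of over-reaction product to target at 30 min

The listed species do not add up to the charge: elm at 5.00 min lacks 44.9%. So I put an unseen intermediate in the chain starting material, intermediate, target, over-reaction product. Between 5.00 min and 10.0 min, elm gains over-reaction product at a pseudo-first-order constant kO, the gain per minute over the mean target, of 0.326 min⁻¹. Oak in the same window gives 0.501 min⁻¹. I count one equivalent of reagent per target and two per over-reaction product, so the mean equivalents left, ρ, are 1.48 in elm and 1.01 in oak. At fixed loadings the catalysts scale with the starting concentration c, so I divide kO by ρ and by c squared. Elm reads 5.87 M⁻² s⁻¹ and oak 5.75 M⁻² s⁻¹, which agree. Their mean is K, the over-reaction constant: kO per equivalent of reagent left and per squared starting concentration, 5.81 M⁻² s⁻¹.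

For the flask at 0.050 M with 2.00 equiv, kO starts at 1.74 min⁻¹. Early on I treat the over-reaction product as a small correction to the target. Intermediate grows with the time t and target with t squared, and integrating kO times target makes the ratio of over-reaction product to target a third of kO·t. At 20 s I commit to 0.193. At 3.0 min the term gives 1.74, which is more than one, so there it is no small correction and serves as a scale; for 30 min I make no number.

The forecast says 0.2, 2.4 and 37, with the ground that late on “reagent starves”.

    starting material + free catalyst → free catalyst + intermediate (k = 0.697 M⁻¹ s⁻¹)
    reagent + second catalyst + intermediate → second catalyst + target (k = 1890 M⁻² s⁻¹)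
    reagent + free catalyst + target → free catalyst + over-reaction product (k = 28.6 M⁻² s⁻¹)

The flask gives 0.205 at 20 s, 2.56 at 3.0 min and 36.1 at 30 min. Target and over-reaction product stand level in the flask at 1.37 min, where a third of kO·t is 0.795, less than the ratio of one. For a neighbouring flask, the same recipe at 0.020 M, K gives kO = 0.279 min⁻¹ and a ratio at 20 s of 0.0310, and that neighbouring flask gives 0.0310.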